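**Assumption:** the target has no stereocentre (the only sp3 ring carbons each carry two identical methyls), so no stereocontrol is needed; the SMILES is taken as one tautomer of the enolized triketone.

**Retrosynthetic overview**
1. Target 8 ⇒ pyran ring removed last: prenal 6 annulated (Knoevenagel/oxa-6π) onto the single free aromatic C–H of dimer 5.
2. 5 ⇒ C2-symmetric methylenebis(phloracetophenone) 3 by one dearomative gem-dimethylation that converts only one of the two identical rings (key step).
3. 3 ⇒ two molecules of 2,4,6-trihydroxyacetophenone 1 + formaldehyde.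
4. Ring order: both carbocycles come from 1; the cyclohexadienone ring is made by dearomatization (step 2); the pyran ring is closed last (step 3).

**Route**

Step 1
Reactants: 1 2,4,6-trihydroxyacetophenone (two molecules)
Product: 3 3,3'-methylenebis(2,4,6-trihydroxyacetophenone), via 3-hydroxymethyl-phloracetophenone 2 (not isolated)
Conditions: 37% aq. HCHO (0.4 equiv per 1), cat. H2SO4, EtOH–H2O, rt, 12 h; 3 precipitates, excess 1 recovered
Reagents that add atoms: formaldehyde, C=O
Why: acid-catalysed hydroxymethylation to 2 followed by Friedel–Crafts alkylation of a second molecule of 1 (Baeyer diarylmethane condensation); the two free ring positions of 1 are equivalent, so one dimer results, and excess 1 plus precipitation of 3 limit trimers; no stereocentre.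

Step 2
Reactants: 3 3,3'-methylenebis(2,4,6-trihydroxyacetophenone)
Product: 5 2-acetyl-6-[(3-acetyl-2,4,6-trihydroxyphenyl)methyl]-3,5-dihydroxy-4,4-dimethylcyclohexa-2,5-dien-1-one, via mono-C-methyl dimer 4 (not isolated)
Conditions: NaOMe (3 equiv), MeI (1.6 equiv), MeOH, 0 °C → rt, N2; then 1 M HCl; unreacted 3 recycled
Reagents that add atoms: iodomethane, CI
Why: Proposed new method: mono-selective dearomative gem-dimethylation of a symmetric bis(acylphloroglucinol); each ring of 3 has one C–H nucleophilic carbon, its phenoxide is C-methylated there to give 4, the now more electron-rich ring is methylated again at the same carbon faster than the untouched ring (the all-or-nothing behaviour of phloroglucinol C-methylation), and the resulting vinylogous acid (pKa about 4–5) sits as a fully substituted, unreactive enolate while MeI is limiting, so one ring is dearomatized and the symmetry is broken; the closest known reaction is the Riedl MeI/NaOMe gem-dimethylation of acylphloroglucinols to acylfilicinic acids; the new quaternary carbon carries two identical methyls, so no stereocentre.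

Step 3
Reactants: 5 2-acetyl-6-[(3-acetyl-2,4,6-trihydroxyphenyl)methyl]-3,5-dihydroxy-4,4-dimethylcyclohexa-2,5-dien-1-one; 6 3-methylbut-2-enal (prenal)
Product: 8 CNP0333383.0 (2-acetyl-6-[(8-acetyl-5,7-dihydroxy-2,2-dimethyl-2H-chromen-6-yl)methyl]-3,5-dihydroxy-4,4-dimethylcyclohexa-2,5-dien-1-one), via o-quinone methide 7 (not isolated)
Conditions: 6 (1.5 equiv), EDDA (30 mol %), THF, 65 °C
Reagents that add atoms: none
Why: amine-catalysed Knoevenagel condensation of prenal at the only C–H nucleophilic carbon of 5 (the dienone ring has none) gives 1-oxatriene 7, whose oxa-6π electrocyclization (formal [3+3] chromene annulation) closes the pyran onto the oxygen next to the acetyl-bearing carbon, the mode expected by analogy with 3-alkyl-acylphloroglucinols, which keeps both OH groups flanking the bridge for the inter-ring hydrogen bonds; the new sp3 carbon carries two methyls, so no stereocentre.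

**Compound list**
1 | 2,4,6-trihydroxyacetophenone (phloracetophenone) | CC(=O)c1c(O)cc(O)cc1O | starting material
2 | 3-(hydroxymethyl)-2,4,6-trihydroxyacetophenone (formed in the flask, not isolated) | CC(=O)c1c(O)cc(O)c(CO)c1O | intermediate
3 | 3,3'-methylenebis(2,4,6-trihydroxyacetophenone) | CC(=O)c1c(O)cc(O)c(Cc2c(O)cc(O)c(C(C)=O)c2O)c1O | intermediate
4 | 1-{3-[(3-acetyl-2,4,6-trihydroxyphenyl)methyl]-2,4,6-trihydroxy-5-methylphenyl}ethanone (mono-C-methyl dimer, not isolated) | CC(=O)c1c(O)c(C)c(O)c(Cc2c(O)cc(O)c(C(C)=O)c2O)c1O | intermediate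
5 | 2-acetyl-6-[(3-acetyl-2,4,6-trihydroxyphenyl)methyl]-3,5-dihydroxy-4,4-dimethylcyclohexa-2,5-dien-1-one | CC(=O)C1=C(O)C(C)(C)C(O)=C(Cc2c(O)cc(O)c(C(C)=O)c2O)C1=O | intermediate
6 | 3-methylbut-2-enal (prenal) | CC(C)=CC=O | starting material
7 | o-quinone methide from 5 and prenal: the former aromatic C–H carbon bears an exocyclic =CH–CH=CMe2 group and the adjacent carbon next to the acetyl-bearing carbon is C=O (not isolated) | CC(=O)C1=C(O)C(C)(C)C(O)=C(CC2=C(O)C(=CC=C(C)C)C(=O)C(C(C)=O)=C2O)C1=O | intermediate
8 | 2-acetyl-6-[(8-acetyl-5,7-dihydroxy-2,2-dimethyl-2H-chromen-6-yl)methyl]-3,5-dihydroxy-4,4-dimethylcyclohexa-2,5-dien-1-one (CNP0333383.0) | CC(=O)C1=C(O)C(C)(C)C(O)=C(Cc2c(O)c3c(c(C(C)=O)c2O)OC(C)(C)C=C3)C1=O | target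

**Totals**
Total step count: 3. Longest linear sequence: 3.

**Steps most likely to fail, with fallbacks**

Step 2 (highest risk). The two rings of 3 react independently, so the mixture of 3, 5 and the doubly dearomatized product can approach the statistical ratio. Intermediate 4 can also be methylated at the bridge-bearing carbon, and alkali can scramble the methylene bridge (rottlerone-type change). The fallback sets out from 1 and comes back to the route at 5. It dearomatizes the monomer before the bridge is made: 1 is gem-dimethylated with MeI/NaOMe in MeOH to acetylfilicinic acid F1. F1 is aminomethylated at its one ring C–H with Eschenmoser's salt (MeCN, rt) to give 2-acetyl-6-[(dimethylamino)methyl]-3,5-dihydroxy-4,4-dimethylcyclohexa-2,5-dien-1-one F2. Heating F2 with excess 1 (dioxane, 90 °C) expels dimethylamine, and the resulting 2-methylene triketone is trapped at carbon by 1 to give 5. Step 3 then follows unchanged.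

Step 3. The pyran may close onto the oxygen next to the bridge carbon instead, giving the 6-acetyl-8-CH2 isomer; I am relying on analogy here, not on a known result for this substrate. The acidic dienone ring may also buffer the amine catalyst and slow the reaction. The fallback sets out from 1 and comes back at 8. It settles the chromene regiochemistry on the monomer: 1 and 6 under EDDA give 8-acetyl-5,7-dihydroxy-2,2-dimethyl-2H-chromene F3, separated from its 6-acetyl isomer at this stage. The one free aromatic C–H of F3 is aminomethylated with Eschenmoser's salt to give 8-acetyl-6-[(dimethylamino)methyl]-5,7-dihydroxy-2,2-dimethyl-2H-chromene F4. Heating F4 with excess 1 gives the unsymmetrical dimer 1-{3-[(8-acetyl-5,7-dihydroxy-2,2-dimethyl-2H-chromen-6-yl)methyl]-2,4,6-trihydroxyphenyl}ethanone F5. F5 has only one ring with a free C–H, which is dearomatized by gem-dimethylation (MeI, NaOMe, MeOH) to give 8.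

Step 1. Compound 3 still has two nucleophilic ring positions and can condense further with formaldehyde to trimers and oligomers. The fallback sets out from 1 and comes back at 3. It delivers the one-carbon unit stepwise: 1 and Eschenmoser's salt (one equivalent, MeCN, rt) give the mono-Mannich base 3-[(dimethylamino)methyl]-2,4,6-trihydroxyacetophenone F6. Heating F6 with excess 1 (dioxane, 90 °C) eliminates dimethylamine, and the o-quinone methide is trapped by 1 to give 3.

**Further compounds**
F1 | step 2 | acetylfilicinic acid (2-acetyl-3,5-dihydroxy-4,4-dimethylcyclohexa-2,5-dien-1-one) | CC(=O)C1=C(O)C(C)(C)C(O)=CC1=O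
F2 | step 2 | 2-acetyl-6-[(dimethylamino)methyl]-3,5-dihydroxy-4,4-dimethylcyclohexa-2,5-dien-1-one | CC(=O)C1=C(O)C(C)(C)C(O)=C(CN(C)C)C1=O
F3 | step 3 | 8-acetyl-5,7-dihydroxy-2,2-dimethyl-2H-chromene | CC(=O)c1c(O)cc(O)c2C=CC(C)(C)Oc12
F4 | step 3 | 8-acetyl-6-[(dimethylamino)methyl]-5,7-dihydroxy-2,2-dimethyl-2H-chromene | CC(=O)c1c(O)c(CN(C)C)c(O)c2C=CC(C)(C)Oc12
F5 | step 3 | 1-{3-[(8-acetyl-5,7-dihydroxy-2,2-dimethyl-2H-chromen-6-yl)methyl]-2,4,6-trihydroxyphenyl}ethanone | CC(=O)c1c(O)cc(O)c(Cc2c(O)c3C=CC(C)(C)Oc3c(C(C)=O)c2O)c1O
F6 | step 1 | 3-[(dimethylamino)methyl]-2,4,6-trihydroxyacetophenone | CC(=O)c1c(O)cc(O)c(CN(C)C)c1O
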